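**Retrosynthetic overview**
- The sulfate is placed late on O7 of a 5,7-diol, where O5–H is tied to the C4 carbonyl. O3, O6 and O4' are benzyl ethers removed at the end, and O3 itself comes from C3 lithiation, borylation and oxidation of a flavone.
- The flavone is cut at three bonds of ring C (O1–C8a, C4–C4a, O1–C2) into a 3,4,5-trioxygenated aryne (ring A) and 3-[4-(benzyloxy)phenyl]propiolic acid (C2, C3, C4, both ring C oxygens, ring B).
- Feature used: in ring A, C8a (bearing O1) and C4a (bearing the C4 acyl carbon) are neighbours, with oxygenated C5 beside C4a and C8–H beside C8a. This is the pattern an oxygen nucleophile leaves on a 3-alkoxyaryne when it adds at the carbon remote from the alkoxy group.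
- The ortho-silyl aryl triflate comes from 3,4,5-trihydroxybenzaldehyde through a symmetric 4-benzyloxy-3,5-bis(methoxymethoxy)phenol. The acid comes from carboxylation of 1-(benzyloxy)-4-ethynylbenzene.
- Ring order: rings A and B are bought; ring C is the only ring formed, in the key step.

Key step: step 7

Remark: the target is drawn as the free aryl hydrogen sulfate. Such acids hydrolyse under their own acidity, so the sulfate is carried as its sodium salt and protonated only in the last operation, cold and with immediate desalting.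

**Route**

Step 1
Reactants: 1 3,4,5-trihydroxybenzaldehyde
Product: 2 4-(benzyloxy)-3,5-dihydroxybenzaldehyde
Conditions: BnBr (1.0 equiv), NaHCO3, DMF, 40 °C
Reagents that add atoms: benzyl bromide, BrCc1ccccc1
Why: Williamson etherification under weak-base control; NaHCO3 ionises only the 4-OH, the most acidic phenol because it is para to the formyl group, so benzylation should go there.

Step 2
Reactants: 2 4-(benzyloxy)-3,5-dihydroxybenzaldehyde
Product: 3 4-(benzyloxy)-3,5-bis(methoxymethoxy)benzaldehyde
Conditions: MOMCl, iPr2NEt, CH2Cl2, 0 °C → rt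
Reagents that add atoms: chloromethyl methyl ether, COCCl
Why: Standard methoxymethyl ether formation (O-alkylation under amine base) on both remaining phenols; the aldehyde and the benzyl ether are inert.

Step 3
Reactants: 3 4-(benzyloxy)-3,5-bis(methoxymethoxy)benzaldehyde
Product: 5 4-(benzyloxy)-3,5-bis(methoxymethoxy)phenol, via aryl formate 4 (not isolated)
Conditions: mCPBA, CH2Cl2, 0 °C → rt; aq NaHCO3 wash; K2CO3 (cat.), MeOH, rt
Reagents that add atoms: 3-chloroperbenzoic acid, OOC(=O)c1cccc(Cl)c1
Why: Baeyer–Villiger oxidation (Dakin-type) in which the electron-rich trialkoxyaryl group migrates in preference to hydride to give formate 4, which methanol then transesterifies to the symmetric phenol.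

Step 4
Reactants: 5 4-(benzyloxy)-3,5-bis(methoxymethoxy)phenol
Product: 6 4-(benzyloxy)-2-bromo-3,5-bis(methoxymethoxy)phenol
Conditions: NBS (1.0 equiv), CH2Cl2, −78 → −20 °C
Reagents that add atoms: N-bromosuccinimide, BrN1C(=O)CCC1=O
Why: Electrophilic aromatic bromination; the two free positions are equivalent and each is ortho to the hydroxyl, so one equivalent of NBS at low temperature should give a single monobromide.

Step 5
Reactants: 6 4-(benzyloxy)-2-bromo-3,5-bis(methoxymethoxy)phenol
Product: 9 4-(benzyloxy)-3,5-bis(methoxymethoxy)-2-(trimethylsilyl)phenyl trifluoromethanesulfonate, via trimethylsilyl ether 7 (not isolated), via lithium 2-silylphenolate 8 (not isolated)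
Conditions: (Me3Si)2NH, THF, 70 °C, then evaporation; n-BuLi, THF, −100 °C; Tf2O, −100 → −78 °C
Reagents that add atoms: hexamethyldisilazane, C[Si](C)(C)N[Si](C)(C)C; trifluoromethanesulfonic anhydride, O=S(=O)(OS(=O)(=O)C(F)(F)F)C(F)(F)F
Why: Established sequence to ortho-silylaryl triflates: O-silylation, bromine–lithium exchange, 1,3 O→C silyl shift (retro-Brook rearrangement) to phenolate 8 and O-triflation; the symmetry of 5 ensures a single isomer with silicon between the triflate and a methoxymethoxy group.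

Step 6
Reactants: 10 1-(benzyloxy)-4-ethynylbenzene
Product: 12 3-[4-(benzyloxy)phenyl]prop-2-ynoic acid, via lithium acetylide 11 (not isolated)
Conditions: n-BuLi, THF, −78 °C; CO2 (gas), −78 °C → rt; aq HCl
Reagents that add atoms: carbon dioxide, O=C=O
Why: Deprotonation of the terminal alkyne and carboxylation of the acetylide with CO2 is the standard route to arylpropiolic acids; the benzyl ether is inert.

Step 7
Reactants: 9 4-(benzyloxy)-3,5-bis(methoxymethoxy)-2-(trimethylsilyl)phenyl trifluoromethanesulfonate (1.5 equiv); 12 3-[4-(benzyloxy)phenyl]prop-2-ynoic acid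
Product: 15 6-(benzyloxy)-2-[4-(benzyloxy)phenyl]-5,7-bis(methoxymethoxy)-4H-chromen-4-one, via aryne 13 (not isolated), via cesium ynone phenolate 14 (not isolated)
Conditions: CsF (4 equiv), THF, 125 °C, sealed tube
Reagents that add atoms: none
Why: Fluoride removes the trimethylsilyl group of 9 with loss of triflate to give aryne 13 and also turns 12 into its cesium carboxylate. The carboxylate oxygen adds to the aryne carbon that becomes C8a, the aryl anion left at C4a attacks the new ester carbonyl through a four-membered alkoxide, and opening of that ring moves the acyl group from oxygen to carbon (a 1,3 anionic Fries-type shift, in sum insertion of the aryne into the acyl C–O bond) to give the ortho-acyl phenolate 14. The closest known reaction type is this same intermolecular C–O addition of carboxylic acids to arynes from silyl triflates and CsF, which with arylpropiolic acids is known to continue to flavones in the same flask. Ring C closes by 6-endo-dig oxa-Michael addition of O1 to C2 of the ynone, preferred over 5-exo-dig attack at C3 because only the conjugate mode leads to a stabilised allenolate, which is then protonated at C3. No stereocentre is formed. The selectivity needed is the direction of the first addition, and it is secured by the methoxymethoxy group on the carbon next to the aryne (the later C5), which distorts the triple bond and stabilises charge at the adjacent carbon (C4a) so that oxygen enters at the remote carbon (C8a); keeping 9 in excess and adding no proton source other than the acid should let acyl transfer outrun protonation of the aryl anion.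

Step 8
Reactants: 15 6-(benzyloxy)-2-[4-(benzyloxy)phenyl]-5,7-bis(methoxymethoxy)-4H-chromen-4-one
Product: 18 6-(benzyloxy)-2-[4-(benzyloxy)phenyl]-3-hydroxy-5,7-bis(methoxymethoxy)-4H-chromen-4-one, via 3-lithioflavone 16 (not isolated), via flavon-3-ylboronate 17 (not isolated)
Conditions: LiN(iPr)2, THF, −78 °C; B(OMe)3, −78 → 0 °C; AcOH, 30% H2O2, 0 °C → rt
Reagents that add atoms: hydrogen peroxide, OO
Why: Lithiation of the vinylic C3–H next to the C4 carbonyl by the amide base, borylation and oxidative boron-to-oxygen 1,2-migration is a known flavone-to-flavonol conversion; −78 °C should keep 16 from opening ring C by beta-elimination of O1.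

Step 9
Reactants: 18 6-(benzyloxy)-2-[4-(benzyloxy)phenyl]-3-hydroxy-5,7-bis(methoxymethoxy)-4H-chromen-4-one
Product: 19 3,6-bis(benzyloxy)-2-[4-(benzyloxy)phenyl]-5,7-bis(methoxymethoxy)-4H-chromen-4-one
Conditions: BnBr, K2CO3, DMF, 50 °C
Reagents that add atoms: benzyl bromide, BrCc1ccccc1
Why: Williamson etherification of the only free hydroxyl; masking O3 now leaves O7 as the only reactive phenol once the acetals are removed.

Step 10
Reactants: 19 3,6-bis(benzyloxy)-2-[4-(benzyloxy)phenyl]-5,7-bis(methoxymethoxy)-4H-chromen-4-one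
Product: 20 3,6-bis(benzyloxy)-2-[4-(benzyloxy)phenyl]-5,7-dihydroxy-4H-chromen-4-one
Conditions: HCl (3 M, cat.), MeOH/THF, 50 °C
Reagents that add atoms: none
Why: Acid-catalysed acetal exchange transfers both methoxymethyl groups to methanol, while benzyl ethers are stable to dilute HCl.

Step 11
Reactants: 20 3,6-bis(benzyloxy)-2-[4-(benzyloxy)phenyl]-5,7-dihydroxy-4H-chromen-4-one
Product: 22 sodium 3,6-bis(benzyloxy)-2-[4-(benzyloxy)phenyl]-5-hydroxy-4-oxo-4H-chromen-7-yl sulfate, via pyridinium sulfate 21 (not isolated)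
Conditions: SO3·pyridine (3 equiv), pyridine, rt; aq NaHCO3; C18 reversed-phase chromatography
Reagents that add atoms: sulfur trioxide–pyridine complex, O=S(=O)=O.c1ccncc1; sodium hydrogen carbonate, [Na+].OC([O-])=O
Why: O-Sulfation of a phenol with an SO3–amine complex; the 5-OH is held in a hydrogen bond to the C4 carbonyl and is poorly nucleophilic, so the free, more acidic 7-OH should react selectively, and NaHCO3 exchanges pyridinium for sodium so that no amine reaches the hydrogenolysis.

Step 12
Reactants: 22 sodium 3,6-bis(benzyloxy)-2-[4-(benzyloxy)phenyl]-5-hydroxy-4-oxo-4H-chromen-7-yl sulfate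
Product: 24 3,5,6-trihydroxy-2-(4-hydroxyphenyl)-4-oxo-4H-chromen-7-yl hydrogen sulfate, via debenzylated sodium sulfate 23 (not isolated)
Conditions: H2 (1 atm), Pd/C (10% palladium on carbon), MeOH/THF, rt; filtration; HCl (1.0 equiv), H2O, 0 °C; C18 desalting, freeze-drying under argon
Reagents that add atoms: none
Why: Catalytic hydrogenolysis cleaves the three benzyl ethers while aryl sulfate salts and the flavonol C2–C3 double bond are retained, and one equivalent of cold HCl then protonates the sulfate to the hydrogen sulfate form.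

**Compound list**

1 | 3,4,5-trihydroxybenzaldehyde | O=Cc1cc(O)c(O)c(O)c1 | starting material
2 | 4-(benzyloxy)-3,5-dihydroxybenzaldehyde | O=Cc1cc(O)c(OCc2ccccc2)c(O)c1 | intermediate
3 | 4-(benzyloxy)-3,5-bis(methoxymethoxy)benzaldehyde | O=Cc1cc(OCOC)c(OCc2ccccc2)c(OCOC)c1 | intermediate
4 | 4-(benzyloxy)-3,5-bis(methoxymethoxy)phenyl formate (not isolated) | O=COc1cc(OCOC)c(OCc2ccccc2)c(OCOC)c1 | intermediate
5 | 4-(benzyloxy)-3,5-bis(methoxymethoxy)phenol | Oc1cc(OCOC)c(OCc2ccccc2)c(OCOC)c1 | intermediate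
6 | 4-(benzyloxy)-2-bromo-3,5-bis(methoxymethoxy)phenol | Oc1cc(OCOC)c(OCc2ccccc2)c(OCOC)c1Br | intermediate
7 | [4-(benzyloxy)-2-bromo-3,5-bis(methoxymethoxy)phenoxy]trimethylsilane (not isolated) | C[Si](C)(C)Oc1cc(OCOC)c(OCc2ccccc2)c(OCOC)c1Br | intermediate
8 | lithium 4-(benzyloxy)-3,5-bis(methoxymethoxy)-2-(trimethylsilyl)phenolate (not isolated) | [Li+].[O-]c1cc(OCOC)c(OCc2ccccc2)c(OCOC)c1[Si](C)(C)C | intermediate
9 | 4-(benzyloxy)-3,5-bis(methoxymethoxy)-2-(trimethylsilyl)phenyl trifluoromethanesulfonate | C[Si](C)(C)c1c(OS(=O)(=O)C(F)(F)F)cc(OCOC)c(OCc2ccccc2)c1OCOC | intermediate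
10 | 1-(benzyloxy)-4-ethynylbenzene | C#Cc1ccc(OCc2ccccc2)cc1 | starting material
11 | {[4-(benzyloxy)phenyl]ethynyl}lithium (not isolated) | [Li]C#Cc1ccc(OCc2ccccc2)cc1 | intermediate
12 | 3-[4-(benzyloxy)phenyl]prop-2-ynoic acid | OC(=O)C#Cc1ccc(OCc2ccccc2)cc1 | intermediate
13 | 4-(benzyloxy)-3,5-bis(methoxymethoxy)benzyne (1,2-didehydrobenzene; not isolated) | COCOC1=C(OCc2ccccc2)C(OCOC)=CC#C1 | intermediate
14 | cesium 4-(benzyloxy)-2-{3-[4-(benzyloxy)phenyl]prop-2-ynoyl}-3,5-bis(methoxymethoxy)phenolate (not isolated) | [Cs+].[O-]c1cc(OCOC)c(OCc2ccccc2)c(OCOC)c1C(=O)C#Cc1ccc(OCc2ccccc2)cc1 | intermediate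
15 | 6-(benzyloxy)-2-[4-(benzyloxy)phenyl]-5,7-bis(methoxymethoxy)-4H-chromen-4-one | O=c1cc(-c2ccc(OCc3ccccc3)cc2)oc2cc(OCOC)c(OCc3ccccc3)c(OCOC)c12 | intermediate
16 | 6-(benzyloxy)-2-[4-(benzyloxy)phenyl]-3-lithio-5,7-bis(methoxymethoxy)-4H-chromen-4-one (not isolated) | [Li]c1c(-c2ccc(OCc3ccccc3)cc2)oc2cc(OCOC)c(OCc3ccccc3)c(OCOC)c2c1=O | intermediate
17 | dimethyl {6-(benzyloxy)-2-[4-(benzyloxy)phenyl]-5,7-bis(methoxymethoxy)-4-oxo-4H-chromen-3-yl}boronate (not isolated) | COB(OC)c1c(-c2ccc(OCc3ccccc3)cc2)oc2cc(OCOC)c(OCc3ccccc3)c(OCOC)c2c1=O | intermediate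
18 | 6-(benzyloxy)-2-[4-(benzyloxy)phenyl]-3-hydroxy-5,7-bis(methoxymethoxy)-4H-chromen-4-one | O=c1c(O)c(-c2ccc(OCc3ccccc3)cc2)oc2cc(OCOC)c(OCc3ccccc3)c(OCOC)c12 | intermediate
19 | 3,6-bis(benzyloxy)-2-[4-(benzyloxy)phenyl]-5,7-bis(methoxymethoxy)-4H-chromen-4-one | O=c1c(OCc2ccccc2)c(-c2ccc(OCc3ccccc3)cc2)oc2cc(OCOC)c(OCc3ccccc3)c(OCOC)c12 | intermediate
20 | 3,6-bis(benzyloxy)-2-[4-(benzyloxy)phenyl]-5,7-dihydroxy-4H-chromen-4-one | O=c1c(OCc2ccccc2)c(-c2ccc(OCc3ccccc3)cc2)oc2cc(O)c(OCc3ccccc3)c(O)c12 | intermediate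
21 | pyridinium 3,6-bis(benzyloxy)-2-[4-(benzyloxy)phenyl]-5-hydroxy-4-oxo-4H-chromen-7-yl sulfate (not isolated) | O=c1c(OCc2ccccc2)c(-c2ccc(OCc3ccccc3)cc2)oc2cc(OS(=O)(=O)[O-])c(OCc3ccccc3)c(O)c12.c1cc[nH+]cc1 | intermediate
22 | sodium 3,6-bis(benzyloxy)-2-[4-(benzyloxy)phenyl]-5-hydroxy-4-oxo-4H-chromen-7-yl sulfate | [Na+].O=c1c(OCc2ccccc2)c(-c2ccc(OCc3ccccc3)cc2)oc2cc(OS(=O)(=O)[O-])c(OCc3ccccc3)c(O)c12 | intermediate
23 | sodium 3,5,6-trihydroxy-2-(4-hydroxyphenyl)-4-oxo-4H-chromen-7-yl sulfate (not isolated) | [Na+].O=c1c(O)c(-c2ccc(O)cc2)oc2cc(OS(=O)(=O)[O-])c(O)c(O)c12 | intermediate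
24 | 3,5,6-trihydroxy-2-(4-hydroxyphenyl)-4-oxo-4H-chromen-7-yl hydrogen sulfate | O=c1c(O)c(-c2ccc(O)cc2)oc2cc(OS(=O)(=O)O)c(O)c(O)c12 | target

**Step count**

Total: 12 steps. Longest linear sequence: 11 steps (steps 1–5 and 7–12, from 1 to 24).

**Steps most likely to fail**

Step 7. The aryl anion formed after carboxylate addition may be protonated before it transfers the acyl group, which would stop at the aryl propiolate ester. The cesium propiolate may also lose CO2 at 125 °C, and excess aryne may arylate phenolate 14 before ring closure. The fallback builds the C4a–C4 bond by acyl-palladium chemistry instead. It sets out from phenol 5 and alkyne 10. Iodination of 5 with N-iodosuccinimide (CH2Cl2, −40 °C) should give 4-(benzyloxy)-2-iodo-3,5-bis(methoxymethoxy)phenol F1. Carbonylative Sonogashira coupling of F1 with 10 (PdCl2(dppf) cat., Et2NH, CO 20 atm, 120 °C) should form 1-[3-(benzyloxy)-6-hydroxy-2,4-bis(methoxymethoxy)phenyl]-3-[4-(benzyloxy)phenyl]prop-2-yn-1-one F2. The amine should close F2 in the same flask by conjugate addition of the phenol, and the route is rejoined at flavone 15.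

Step 8. The 3-lithio species may open ring C by beta-elimination of the O1 phenolate, deprotonation may be incomplete, or the base may add to the carbonyl. The fallback oxidises the C2–C3 double bond electrophilically. It sets out from flavone 15. Dimethyldioxirane (acetone/CH2Cl2, 0 °C → rt) should give racemic 2,3-epoxy-6-(benzyloxy)-2-[4-(benzyloxy)phenyl]-5,7-bis(methoxymethoxy)chroman-4-one F3 (flavone numbering). Brief treatment of F3 with catalytic p-TsOH (CH2Cl2, 0 °C) should open the epoxide at C2 with loss of the C3 proton, and the route is rejoined at flavonol 18.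

Step 11. Sulfation may also occur at O5 if forced, or stay incomplete, and the sulfate or material may be lost while the polar salt is isolated. The fallback introduces the sulfate as a neutral, chromatographable diester. It sets out from diol 20. 2,2,2-Trichloroethyl chlorosulfate (Et3N, DMAP, THF, rt) should give 3,6-bis(benzyloxy)-2-[4-(benzyloxy)phenyl]-5-hydroxy-4-oxo-4H-chromen-7-yl 2,2,2-trichloroethyl sulfate F4, purified on silica. Reductive fragmentation of the trichloroethyl group (Zn dust, HCO2NH4, MeOH, rt) should give ammonium 3,6-bis(benzyloxy)-2-[4-(benzyloxy)phenyl]-5-hydroxy-4-oxo-4H-chromen-7-yl sulfate F5. Evaporation of F5 from aqueous NaHCO3 exchanges the cation, and the route is rejoined at sodium salt 22.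

**Further compounds**

F1 | step 7 | 4-(benzyloxy)-2-iodo-3,5-bis(methoxymethoxy)phenol | Oc1cc(OCOC)c(OCc2ccccc2)c(OCOC)c1I
F2 | step 7 | 1-[3-(benzyloxy)-6-hydroxy-2,4-bis(methoxymethoxy)phenyl]-3-[4-(benzyloxy)phenyl]prop-2-yn-1-one | Oc1cc(OCOC)c(OCc2ccccc2)c(OCOC)c1C(=O)C#Cc1ccc(OCc2ccccc2)cc1
F3 | step 8 | racemic 2,3-epoxy-6-(benzyloxy)-2-[4-(benzyloxy)phenyl]-5,7-bis(methoxymethoxy)chroman-4-one (one enantiomer drawn) | O=C1[C@H]2O[C@@]2(c3ccc(OCc4ccccc4)cc3)Oc3cc(OCOC)c(OCc4ccccc4)c(OCOC)c13
F4 | step 11 | 3,6-bis(benzyloxy)-2-[4-(benzyloxy)phenyl]-5-hydroxy-4-oxo-4H-chromen-7-yl 2,2,2-trichloroethyl sulfate | O=c1c(OCc2ccccc2)c(-c2ccc(OCc3ccccc3)cc2)oc2cc(OS(=O)(=O)OCC(Cl)(Cl)Cl)c(OCc3ccccc3)c(O)c12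
F5 | step 11 | ammonium 3,6-bis(benzyloxy)-2-[4-(benzyloxy)phenyl]-5-hydroxy-4-oxo-4H-chromen-7-yl sulfate | [NH4+].O=c1c(OCc2ccccc2)c(-c2ccc(OCc3ccccc3)cc2)oc2cc(OS(=O)(=O)[O-])c(OCc3ccccc3)c(O)c12
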